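The route rests on cutting the bond between C6 of the cyclohexene ring (C1 quaternary, C4 methyl-bearing, C6 aryl-bearing) and C8 of coumarin B. Coumarin B stands cis to the styryl carbon on C1, and its ring oxygen O1 is ortho to that bond, so a carboxyl on C1 can be tied to this oxygen as an aryl ester. Ionising a tertiary allylic alcohol at C4 then lets the tethered 3,5-dimethoxyphenyl ring attack C6, which makes the C6–aryl bond, the C6 stereocentre and a temporary lactone in one operation. The precursor is the 3,5-dimethoxyphenyl ester of (1S)-4-hydroxy-1,4-dimethylcyclohex-2-ene-1-carboxylic acid, made from an asymmetric Diels–Alder adduct.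

Key step: step 6

Assumption: the (S)-configured oxazaborolidinium catalyst of step 1 is taken to expose the Re face of C2 of bound methacrolein, as its formyl C–H···O binding model predicts, which gives (S)-3; the mirror-image catalyst would be used if the opposite sense were found.

Step 1
Reactants: 1 methacrolein (2-methylprop-2-enal); 2 isoprene (2-methylbuta-1,3-diene)
Product: 3 (1S)-1,4-dimethylcyclohex-3-ene-1-carbaldehyde
Conditions: (S)-3,3-diphenyl-1-(2-methylphenyl)tetrahydro-1H,3H-pyrrolo[1,2-c][1,3,2]oxazaborole (10 mol %), Tf2NH (8 mol %), isoprene (3 equiv), CH2Cl2, −78 °C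
Reagents that add atoms: none
Why: Catalytic enantioselective Diels–Alder reaction of a 2-substituted acrolein activated by a protonated oxazaborolidine; isoprene adds with "para" regiochemistry to the Re face of C2 of the boron-bound s-trans enal, which sets the quaternary carbon as S.

Step 2
Reactants: 3 (1S)-1,4-dimethylcyclohex-3-ene-1-carbaldehyde
Product: 4 (1S)-1,4-dimethylcyclohex-3-ene-1-carboxylic acid
Conditions: NaClO2, NaH2PO4, 2-methylbut-2-ene (20 equiv), t-BuOH/H2O, 0 to 23 °C
Reagents that add atoms: sodium chlorite, [Na+].[O-]Cl=O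
Why: Pinnick oxidation of an aldehyde that has no α-hydrogen, so the stereocentre cannot epimerise, while the large excess of 2-methylbut-2-ene traps hypochlorous acid before it reaches the ring alkene.

Step 3
Reactants: 4 (1S)-1,4-dimethylcyclohex-3-ene-1-carboxylic acid; 5 3,5-dimethoxyphenol
Product: 6 3,5-dimethoxyphenyl (1S)-1,4-dimethylcyclohex-3-ene-1-carboxylate
Conditions: N,N'-diisopropylcarbodiimide, DMAP (0.3 equiv), CH2Cl2, 23 °C
Reagents that add atoms: none
Why: Steglich esterification through the acylpyridinium ion, which acylates phenols well even from α-quaternary acids; the aryl ester is installed before the C4 hydroxyl exists, so no hydroxy acid that could lactonise across the ring ever has to be activated.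

Step 4
Reactants: 6 3,5-dimethoxyphenyl (1S)-1,4-dimethylcyclohex-3-ene-1-carboxylate
Product: 7 3,5-dimethoxyphenyl (1S)-4-hydroxy-1,4-dimethyl-3-(phenylselanyl)cyclohexane-1-carboxylate (3,4-trans, both diastereomers relative to C1)
Conditions: PhSeCl (1.05 equiv), MeCN/H2O 5:1, 0 to 23 °C
Reagents that add atoms: benzeneselenenyl chloride, Cl[Se]c1ccccc1; water, O
Why: Hydroxyselenation of a trisubstituted alkene, in which the seleniranium ion is opened anti by water at the tertiary carbon C4 (Markovnikov) and the large excess of water outruns the weakly nucleophilic ester carbonyl; the configurations at C3 and C4 need no control because steps 5 and 6 erase them.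

Step 5
Reactants: 7 3,5-dimethoxyphenyl (1S)-4-hydroxy-1,4-dimethyl-3-(phenylselanyl)cyclohexane-1-carboxylate
Product: 9 3,5-dimethoxyphenyl (1S)-4-hydroxy-1,4-dimethylcyclohex-2-ene-1-carboxylate (both C4 epimers), via selenoxide 8 (not isolated)
Conditions: mCPBA (1.05 equiv), CH2Cl2, −78 °C; then i-Pr2NEt, −78 to 23 °C; chromatography on Et3N-washed silica
Reagents that add atoms: none
Why: Selenide oxidation followed by selenoxide syn-elimination, which can run only toward C2 because C4 carries no hydrogen, so the alkene lands at C2=C3 next to the quaternary carbon and the tertiary allylic alcohol is left in place.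

Step 6
Reactants: 9 3,5-dimethoxyphenyl (1S)-4-hydroxy-1,4-dimethylcyclohex-2-ene-1-carboxylate
Product: 11 (6aS,10aS)-1,3-dimethoxy-6a,9-dimethyl-6a,7,8,10a-tetrahydro-6H-benzo[c]chromen-6-one (cis-fused), via allyl cation 10 (not isolated)
Conditions: BF3·OEt2 (20 mol %), 4 Å molecular sieves, CH2Cl2 (0.01 M), −40 to 0 °C; NaHCO3 quench at 0 °C
Reagents that add atoms: none
Why: Proposed new method: BF3 ionises the tertiary allylic C4–OH of either epimer to allyl cation 10 (C4–C3–C2 of the ester, C4–C5–C6 of the target ring), the aryl ester turns into its s-cis form, and the ring carbon ortho to the ester oxygen (ortho to one methoxy, para to the other) attacks the secondary allyl terminus next to C1 before proton loss restores the arene; the closest known reactions are the BF3-mediated Friedel–Crafts allylation of resorcinols and phloroglucinol ethers by cyclic tertiary allylic alcohols and the acid cyclisation of electron-rich aryl cinnamates to 4-substituted dihydrocoumarins, which closes the same lactone from the same ester conformer. The six-membered lactone closes in a 6-exo-trig sense at the allyl terminus, with the arene π bond inside the new ring. The new stereocentre (C10a of 11) is controlled by C1, because the arene must approach perpendicular to the allyl plane and a six-membered tether anchored on the C1 carboxyl allows this only on the face that the carboxyl occupies, so the fusion is cis, whereas a trans fusion would need an in-plane approach. The step needs attack at C2 and not C4, which the tether secures because reaching C4 would require a bridged ring, and it needs ring closure to beat elimination and intermolecular alkylation, which high dilution secures together with the fact that any diene formed by proton loss is re-protonated to the same cation. The two ortho carbons of the symmetric aryl ring are equivalent, so no positional isomer on the arene can arise.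

Step 7
Reactants: 11 (6aS,10aS)-1,3-dimethoxy-6a,9-dimethyl-6a,7,8,10a-tetrahydro-6H-benzo[c]chromen-6-one
Product: 12 (6aS,10aS)-1,3-dimethoxy-6a,9-dimethyl-6a,7,8,10a-tetrahydro-6H-benzo[c]chromen-6-ol (both C6 epimers)
Conditions: i-Bu2AlH (1.2 equiv), CH2Cl2, −78 °C; aqueous Rochelle salt
Reagents that add atoms: none
Why: Partial reduction of an aryl lactone to the lactol, whose tetrahedral aluminate is stable at −78 °C and shielded by the neighbouring quaternary carbon, so over-reduction is held back and neither stereocentre is touched.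

Step 8
Reactants: 12 (6aS,10aS)-1,3-dimethoxy-6a,9-dimethyl-6a,7,8,10a-tetrahydro-6H-benzo[c]chromen-6-ol
Product: 13 2-[(1R,6R)-6-ethenyl-3,6-dimethylcyclohex-2-en-1-yl]-3,5-dimethoxyphenol
Conditions: Ph3PCH3Br (3.5 equiv), KOt-Bu (3.3 equiv), THF, 0 to 50 °C
Reagents that add atoms: methyltriphenylphosphonium bromide, C[P+](c1ccccc1)(c1ccccc1)c1ccccc1.[Br-]
Why: Wittig methylenation of the lactol through its open phenoxide–aldehyde form, a reaction that tolerates α-quaternary aldehydes and touches no stereocentre because the aldehyde carbon has no α-hydrogen.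

Step 9
Reactants: 13 2-[(1R,6R)-6-ethenyl-3,6-dimethylcyclohex-2-en-1-yl]-3,5-dimethoxyphenol
Product: 14 3-[(1R,6R)-6-ethenyl-3,6-dimethylcyclohex-2-en-1-yl]-2-hydroxy-4,6-dimethoxybenzaldehyde
Conditions: MgCl2, Et3N, (CH2O)n, MeCN, 80 °C
Reagents that add atoms: formaldehyde (as paraformaldehyde), C=O
Why: Magnesium-mediated ortho-formylation of a phenol, in which the magnesium phenoxide delivers formaldehyde to the single free ortho carbon and a second formaldehyde takes up hydride, so the carbon between the two methoxy groups is not reached and the acid-free medium spares both alkenes.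

Step 10
Reactants: 14 3-[(1R,6R)-6-ethenyl-3,6-dimethylcyclohex-2-en-1-yl]-2-hydroxy-4,6-dimethoxybenzaldehyde
Product: 16 8-[(1R,6R)-6-ethenyl-3,6-dimethylcyclohex-2-en-1-yl]-5,7-dimethoxy-2H-chromen-2-one, via acyl ylide 15 (not isolated)
Conditions: Ph3P=C=C=O (1.3 equiv), toluene, 110 °C
Reagents that add atoms: (triphenylphosphoranylidene)ketene, O=C=C=P(c1ccccc1)(c1ccccc1)c1ccccc1
Why: Addition of the phenol O–H across the cumulated ylide gives an aryl phosphoranylideneacetate that closes by intramolecular Wittig reaction onto the ortho aldehyde, the ring forcing the cis alkene so that the pyranone of coumarin B forms directly at a temperature far below that at which the 1,5-diene could undergo Cope rearrangement.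

Step 11
Reactants: 17 5,7-dimethoxycoumarin (5,7-dimethoxy-2H-chromen-2-one)
Product: 18 8-iodo-5,7-dimethoxy-2H-chromen-2-one
Conditions: N-iodosuccinimide (1.05 equiv), CF3CO2H (cat.), MeCN, 23 °C
Reagents that add atoms: N-iodosuccinimide, O=C1CCC(=O)N1I
Why: Electrophilic aromatic iodination at C8, which is ortho to the 7-methoxy group and to O1 and para to the 5-methoxy group, and is more open than C6 because the peri C4–H turns the 5-methoxy methyl toward C6.

Step 12
Reactants: 16 8-[(1R,6R)-6-ethenyl-3,6-dimethylcyclohex-2-en-1-yl]-5,7-dimethoxy-2H-chromen-2-one; 18 8-iodo-5,7-dimethoxy-2H-chromen-2-one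
Product: 19 8-[(1R,6R)-6-[(E)-2-(5,7-dimethoxy-2-oxo-2H-chromen-8-yl)ethenyl]-3,6-dimethylcyclohex-2-en-1-yl]-5,7-dimethoxy-2H-chromen-2-one (target)
Conditions: Pd(OAc)2 (10 mol %), n-Bu4NCl, NaHCO3, DMF, 90 °C
Reagents that add atoms: none
Why: Mizoroki–Heck coupling under ligand-free phase-transfer conditions, in which the aryl group adds to the terminal vinyl carbon and the only β-hydrogens sit on the new benzylic carbon because C1 is quaternary, so a single (E)-styrene forms without alkene migration while the trisubstituted ring alkene and the coumarin C3=C4 bonds are poor acceptors.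

Compound list
1 | methacrolein (2-methylprop-2-enal) | CC(=C)C=O | starting material
2 | isoprene (2-methylbuta-1,3-diene) | CC(=C)C=C | starting material
3 | (1S)-1,4-dimethylcyclohex-3-ene-1-carbaldehyde | O=C[C@@]1(C)CCC(C)=CC1 | intermediate
4 | (1S)-1,4-dimethylcyclohex-3-ene-1-carboxylic acid | OC(=O)[C@@]1(C)CCC(C)=CC1 | intermediate
5 | 3,5-dimethoxyphenol | COc1cc(O)cc(OC)c1 | starting material
6 | 3,5-dimethoxyphenyl (1S)-1,4-dimethylcyclohex-3-ene-1-carboxylate | COc1cc(OC)cc(OC(=O)[C@@]2(C)CCC(C)=CC2)c1 | intermediate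
7 | 3,5-dimethoxyphenyl (1S)-4-hydroxy-1,4-dimethyl-3-(phenylselanyl)cyclohexane-1-carboxylate (3,4-trans, both diastereomers) | COc1cc(OC)cc(OC(=O)[C@@]2(C)CCC(C)(O)C([Se]c3ccccc3)C2)c1 | intermediate
8 | 3,5-dimethoxyphenyl (1S)-3-(benzeneseleninyl)-4-hydroxy-1,4-dimethylcyclohexane-1-carboxylate (selenoxide) | COc1cc(OC)cc(OC(=O)[C@@]2(C)CCC(C)(O)C([Se](=O)c3ccccc3)C2)c1 | intermediate (not isolated)
9 | 3,5-dimethoxyphenyl (1S)-4-hydroxy-1,4-dimethylcyclohex-2-ene-1-carboxylate (both C4 epimers) | COc1cc(OC)cc(OC(=O)[C@@]2(C)CCC(C)(O)C=C2)c1 | intermediate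
10 | (4S)-4-[(3,5-dimethoxyphenoxy)carbonyl]-1,4-dimethylcyclohex-2-en-1-ylium (allyl cation) | COc1cc(OC)cc(OC(=O)[C@@]2(C)CC[C+](C)C=C2)c1 | intermediate (not isolated)
11 | (6aS,10aS)-1,3-dimethoxy-6a,9-dimethyl-6a,7,8,10a-tetrahydro-6H-benzo[c]chromen-6-one | O=C2[C@@]1(C)CCC(C)=C[C@H]1c1c(OC)cc(OC)cc1O2 | intermediate
12 | (6aS,10aS)-1,3-dimethoxy-6a,9-dimethyl-6a,7,8,10a-tetrahydro-6H-benzo[c]chromen-6-ol (both C6 epimers) | OC2[C@@]1(C)CCC(C)=C[C@H]1c1c(OC)cc(OC)cc1O2 | intermediate
13 | 2-[(1R,6R)-6-ethenyl-3,6-dimethylcyclohex-2-en-1-yl]-3,5-dimethoxyphenol | C=C[C@@]1(C)CCC(C)=C[C@H]1c1c(OC)cc(OC)cc1O | intermediate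
14 | 3-[(1R,6R)-6-ethenyl-3,6-dimethylcyclohex-2-en-1-yl]-2-hydroxy-4,6-dimethoxybenzaldehyde | C=C[C@@]1(C)CCC(C)=C[C@H]1c1c(OC)cc(OC)c(C=O)c1O | intermediate
15 | 2-[(1R,6R)-6-ethenyl-3,6-dimethylcyclohex-2-en-1-yl]-6-formyl-3,5-dimethoxyphenyl (triphenylphosphoranylidene)acetate | C=C[C@@]1(C)CCC(C)=C[C@H]1c1c(OC)cc(OC)c(C=O)c1OC(=O)C=P(c1ccccc1)(c1ccccc1)c1ccccc1 | intermediate (not isolated)
16 | 8-[(1R,6R)-6-ethenyl-3,6-dimethylcyclohex-2-en-1-yl]-5,7-dimethoxy-2H-chromen-2-one | C=C[C@@]1(C)CCC(C)=C[C@H]1c1c(OC)cc(OC)c2ccc(=O)oc12 | intermediate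
17 | 5,7-dimethoxy-2H-chromen-2-one (5,7-dimethoxycoumarin) | COc1cc(OC)c2ccc(=O)oc2c1 | starting material
18 | 8-iodo-5,7-dimethoxy-2H-chromen-2-one | COc1cc(OC)c2ccc(=O)oc2c1I | intermediate
19 | 8-[(1R,6R)-6-[(E)-2-(5,7-dimethoxy-2-oxo-2H-chromen-8-yl)ethenyl]-3,6-dimethylcyclohex-2-en-1-yl]-5,7-dimethoxy-2H-chromen-2-one | COc1cc(OC)c2ccc(=O)oc2c1/C=C/[C@@]1(C)CCC(C)=C[C@H]1c1c(OC)cc(OC)c2ccc(=O)oc12 | target

Total step count: 12. Longest linear sequence: 11 steps (steps 1 to 10, then step 12); step 11 is a one-step side branch.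

Steps most likely to fail

Step 6 (Proposed new method). The ring-closing s-cis ester conformer is sparsely populated, so after ionisation the cation may be lost to oligomerisation, to acyl transfer onto the C4 oxygen with loss of the phenol, or to acid-driven migration of the product alkene. The fallback uses known chemistry and builds the cyclohexene with coumarin B already on it. It sets out from iodide 18. Heck coupling with 2-methylbut-3-en-2-ol (Pd(OAc)2, n-Bu4NCl, NaHCO3, DMF, 80 °C) should give the allylic alcohol (E)-8-(3-hydroxy-3-methylbut-1-en-1-yl)-5,7-dimethoxy-2H-chromen-2-one F1. Dehydration (pyridinium p-toluenesulfonate, toluene, 80 °C) should give the diene (E)-5,7-dimethoxy-8-(3-methylbuta-1,3-dien-1-yl)-2H-chromen-2-one F2, which is used at once because it dimerises on standing. The oxazaborolidinium-catalysed Diels–Alder reaction of F2 with methacrolein 1 (conditions of step 1, higher catalyst loading, ortho regiochemistry, formyl group endo, same enal face) should give (1S,2S)-2-(5,7-dimethoxy-2-oxo-2H-chromen-8-yl)-1,4-dimethylcyclohex-3-ene-1-carbaldehyde F3 with both stereocentres set. Chemoselective methylenation of the aldehyde (Zn, CH2Br2, TiCl4, THF, 0 °C) then gives vinyl coumarin 16, where the fallback comes back to the route ahead of step 12.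

Step 12. Oxidative addition and alkene insertion between a di-ortho-substituted, electron-rich aryl iodide and a vinyl group on a quaternary carbon may be so slow that catalyst decay and reductive deiodination take over. The fallback replaces the Heck insertion by a Suzuki–Miyaura coupling of an (E)-alkenylboronate and sets out from lactol 12. Seyferth–Gilbert homologation in its one-pot form (dimethyl (1-diazo-2-oxopropyl)phosphonate, K2CO3, MeOH, 23 °C) should give the alkyne 2-[(1R,6S)-6-ethynyl-3,6-dimethylcyclohex-2-en-1-yl]-3,5-dimethoxyphenol F4. The conditions of step 9 should give 3-[(1R,6S)-6-ethynyl-3,6-dimethylcyclohex-2-en-1-yl]-2-hydroxy-4,6-dimethoxybenzaldehyde F5, and those of step 10 should give 8-[(1R,6S)-6-ethynyl-3,6-dimethylcyclohex-2-en-1-yl]-5,7-dimethoxy-2H-chromen-2-one F6. Syn-hydroboration with pinacolborane and catalytic Cp2Zr(H)Cl (CH2Cl2, 23 °C) should give 8-[(1R,6R)-3,6-dimethyl-6-[(E)-2-(4,4,5,5-tetramethyl-1,3,2-dioxaborolan-2-yl)ethenyl]cyclohex-2-en-1-yl]-5,7-dimethoxy-2H-chromen-2-one F7. Coupling of F7 with iodide 18 (Pd(dppf)Cl2, K3PO4, dioxane/H2O, 70 °C) then gives target 19, where the fallback comes back to the route.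

Step 4. The seleniranium ion may be captured by the ester carbonyl across the ring, with loss of the phenol, or the electrophilic selenium may attack the electron-rich arene instead of the alkene. The fallback avoids electrophilic selenium and sets out from alkene 6. A Schenck ene reaction with singlet oxygen (O2, visible light, tetraphenylporphyrin, CH2Cl2, −20 °C) should give 3,5-dimethoxyphenyl (1S)-4-hydroperoxy-1,4-dimethylcyclohex-2-ene-1-carboxylate F8 beside secondary regioisomers that are removed by chromatography. Reduction with PPh3 gives alcohol 9, where the fallback comes back to the route ahead of step 6.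

Further compounds
F1 | step 6 | (E)-8-(3-hydroxy-3-methylbut-1-en-1-yl)-5,7-dimethoxy-2H-chromen-2-one | COc1cc(OC)c2ccc(=O)oc2c1/C=C/C(C)(C)O
F2 | step 6 | (E)-5,7-dimethoxy-8-(3-methylbuta-1,3-dien-1-yl)-2H-chromen-2-one | COc1cc(OC)c2ccc(=O)oc2c1/C=C/C(C)=C
F3 | step 6 | (1S,2S)-2-(5,7-dimethoxy-2-oxo-2H-chromen-8-yl)-1,4-dimethylcyclohex-3-ene-1-carbaldehyde | O=C[C@@]1(C)CCC(C)=C[C@H]1c1c(OC)cc(OC)c2ccc(=O)oc12
F4 | step 12 | 2-[(1R,6S)-6-ethynyl-3,6-dimethylcyclohex-2-en-1-yl]-3,5-dimethoxyphenol | C#C[C@@]1(C)CCC(C)=C[C@H]1c1c(OC)cc(OC)cc1O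
F5 | step 12 | 3-[(1R,6S)-6-ethynyl-3,6-dimethylcyclohex-2-en-1-yl]-2-hydroxy-4,6-dimethoxybenzaldehyde | C#C[C@@]1(C)CCC(C)=C[C@H]1c1c(OC)cc(OC)c(C=O)c1O
F6 | step 12 | 8-[(1R,6S)-6-ethynyl-3,6-dimethylcyclohex-2-en-1-yl]-5,7-dimethoxy-2H-chromen-2-one | C#C[C@@]1(C)CCC(C)=C[C@H]1c1c(OC)cc(OC)c2ccc(=O)oc12
F7 | step 12 | 8-[(1R,6R)-3,6-dimethyl-6-[(E)-2-(4,4,5,5-tetramethyl-1,3,2-dioxaborolan-2-yl)ethenyl]cyclohex-2-en-1-yl]-5,7-dimethoxy-2H-chromen-2-one | CC1(C)OB(/C=C/[C@@]2(C)CCC(C)=C[C@H]2c2c(OC)cc(OC)c3ccc(=O)oc23)OC1(C)C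
F8 | step 4 | 3,5-dimethoxyphenyl (1S)-4-hydroperoxy-1,4-dimethylcyclohex-2-ene-1-carboxylate | COc1cc(OC)cc(OC(=O)[C@@]2(C)CCC(C)(OO)C=C2)c1
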